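**Retrosynthetic overview**

- The target is reached from a fully protected isoflavone by desilylation at O4', O-prenylation and acid removal of the two MOM groups. Rings A and B are bought as arenes; ring C is the only ring built, and it is built last.
- Ring C is opened at C2=C3, the one double bond of ring C that is not shared with ring A. C2 is the enol-ether CH on O1, and C3 carries ring B beside the C4 carbonyl. The strategy rests on this O1–C2=C3–C4(=O) enol ether–enone unit, which ring-closing metathesis of an aryl vinyl ether with a 1,1-disubstituted enone alkene should deliver.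
- The diene comes from MnO2 oxidation of an allylic alcohol. That alcohol comes from 1,2-addition of a Shapiro-derived 1-arylvinyllithium (ring B, from 2,5-dimethoxybenzaldehyde) to 2,4-bis(methoxymethoxy)-6-(vinyloxy)benzaldehyde (ring A, from 2,4,6-trihydroxybenzaldehyde).
- The vinyl ether is installed on the aldehyde before the fragments are joined, because a free ortho phenol beside the α-aryl enone would close by oxa-Michael addition to an isoflavanone. O4' is held as a silyl ether during metathesis because a prenyl alkene could exchange with the ethylene formed.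

Key step: step 10

Remark on the chemistry: the carbinol centre of 14 forms racemic and is erased in step 9; hydrazone 11 is drawn as its expected major E isomer; the target has no stereocentre.

**Route**

Step 1
Reactants: 1 2,4,6-trihydroxybenzaldehyde
Product: 2 2-hydroxy-4,6-bis(methoxymethoxy)benzaldehyde
Conditions: MOMCl (2.2 equiv), i-Pr2NEt (3 equiv), CH2Cl2, 0 °C → rt
Reagents that add atoms: chloromethyl methyl ether, COCCl
Why: O-alkylation of the two more acidic, unchelated phenols should stop at the bis-acetal because the remaining ortho hydroxyl is hydrogen-bonded to the aldehyde (selective MOM protection of an acylphloroglucinol).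

Step 2
Reactants: 2 2-hydroxy-4,6-bis(methoxymethoxy)benzaldehyde
Product: 3 2,4-bis(methoxymethoxy)-6-(vinyloxy)benzaldehyde
Conditions: 2,4,6-trivinylcyclotriboroxane·pyridine (0.7 equiv), Cu(OAc)2 (1 equiv), pyridine (10 equiv), CH2Cl2, rt, air
Reagents that add atoms: 2,4,6-trivinylcyclotriboroxane–pyridine complex, C=CB1OB(C=C)OB(C=C)O1.c1ccncc1
Why: Chan–Lam-type O-vinylation, in which the vinyl group is transferred from boron to the divalent copper phenoxide and C–O reductive elimination follows air oxidation to trivalent copper, should convert the phenol into the aryl vinyl ether under neutral conditions that leave the aldehyde and MOM ethers untouched.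

Step 3
Reactants: 4 2,5-dimethoxybenzaldehyde
Product: 6 2,5-dimethoxyphenol, via 2,5-dimethoxyphenyl formate 5 (not isolated)
Conditions: mCPBA (1.3 equiv), CH2Cl2, 0 °C → rt; aqueous wash; then K2CO3 (cat.), MeOH, rt
Reagents that add atoms: meta-chloroperoxybenzoic acid, OOC(=O)c1cccc(Cl)c1
Why: Baeyer–Villiger (Dakin-type) oxidation of the electron-rich benzaldehyde proceeds by aryl migration to the aryl formate, which is methanolysed to the phenol.

Step 4
Reactants: 6 2,5-dimethoxyphenol
Product: 7 4-bromo-2,5-dimethoxyphenol
Conditions: NBS (1.0 equiv), MeCN, −20 °C → 0 °C, dark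
Reagents that add atoms: N-bromosuccinimide, O=C1CCC(=O)N1Br
Why: Electrophilic aromatic bromination should go to C4, the only position that is para to the hydroxyl and ortho to a methoxy group, since C6 is flanked by two oxygen substituents.

Step 5
Reactants: 7 4-bromo-2,5-dimethoxyphenol
Product: 8 (4-bromo-2,5-dimethoxyphenoxy)triisopropylsilane
Conditions: TIPSCl (1.2 equiv), imidazole (2.5 equiv), DMF, rt
Reagents that add atoms: triisopropylsilyl chloride, CC(C)[Si](Cl)(C(C)C)C(C)C
Why: Standard silylation of a phenol gives an aryl triisopropylsilyl ether that is robust towards the organolithium, oxidation and metathesis steps ahead.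

Step 6
Reactants: 8 (4-bromo-2,5-dimethoxyphenoxy)triisopropylsilane
Product: 10 1-[2,5-dimethoxy-4-(triisopropylsilyloxy)phenyl]ethan-1-one, via aryllithium 9 (not isolated)
Conditions: n-BuLi (1.05 equiv), THF, −78 °C; then MeC(O)N(OMe)Me, −78 °C → 0 °C
Reagents that add atoms: N-methoxy-N-methylacetamide, CON(C)C(C)=O
Why: Bromine–lithium exchange followed by Weinreb amide acylation should give the methyl ketone without over-addition, because the chelated tetrahedral intermediate survives until the quench.

Step 7
Reactants: 10 1-[2,5-dimethoxy-4-(triisopropylsilyloxy)phenyl]ethan-1-one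
Product: 11 (E)-N'-{1-[2,5-dimethoxy-4-(triisopropylsilyloxy)phenyl]ethylidene}-2,4,6-triisopropylbenzenesulfonohydrazide
Conditions: 2,4,6-triisopropylbenzenesulfonyl hydrazide (1.05 equiv), HCl (cat.), MeOH/THF, rt
Reagents that add atoms: 2,4,6-triisopropylbenzenesulfonyl hydrazide, CC(C)c1cc(C(C)C)c(S(=O)(=O)NN)c(C(C)C)c1
Why: Acid-catalysed condensation of the ketone with the sulfonyl hydrazide gives the hydrazone, with the sulfonamide expected syn to the methyl group as the Shapiro reaction requires.

Step 8
Reactants: 11 (E)-N'-{1-[2,5-dimethoxy-4-(triisopropylsilyloxy)phenyl]ethylidene}-2,4,6-triisopropylbenzenesulfonohydrazide; 3 2,4-bis(methoxymethoxy)-6-(vinyloxy)benzaldehyde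
Product: 14 1-[2,4-bis(methoxymethoxy)-6-(vinyloxy)phenyl]-2-[2,5-dimethoxy-4-(triisopropylsilyloxy)phenyl]prop-2-en-1-ol (racemic), via dilithiated hydrazone 12 (not isolated), via arylvinyllithium 13 (not isolated)
Conditions: n-BuLi (2.1 equiv), THF, −78 °C → 0 °C (N2 evolution); then 3 (0.9 equiv), −78 °C → 0 °C
Reagents that add atoms: none
Why: In this Shapiro reaction the hydrazone dianion loses sulfinate and N2 to give the 1-arylvinyllithium (the isopropyl groups block ortho-lithiation of the sulfonyl ring), which adds 1,2 to the aldehyde; the new carbinol centre is formed without control and is removed in step 9.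

Step 9
Reactants: 14 1-[2,4-bis(methoxymethoxy)-6-(vinyloxy)phenyl]-2-[2,5-dimethoxy-4-(triisopropylsilyloxy)phenyl]prop-2-en-1-ol
Product: 15 1-[2,4-bis(methoxymethoxy)-6-(vinyloxy)phenyl]-2-[2,5-dimethoxy-4-(triisopropylsilyloxy)phenyl]prop-2-en-1-one
Conditions: MnO2 (activated, excess), CH2Cl2, rt
Reagents that add atoms: none
Why: The alcohol is both benzylic and allylic, so MnO2 oxidation should give the enone under neutral conditions that spare the acid-sensitive vinyl and MOM ethers.

Step 10
Reactants: 15 1-[2,4-bis(methoxymethoxy)-6-(vinyloxy)phenyl]-2-[2,5-dimethoxy-4-(triisopropylsilyloxy)phenyl]prop-2-en-1-one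
Product: 16 3-[2,5-dimethoxy-4-(triisopropylsilyloxy)phenyl]-5,7-bis(methoxymethoxy)-4H-chromen-4-one
Conditions: second-generation Grubbs catalyst RuCl2(=CHPh)(H2IMes)(PCy3) (10 mol %, two portions), toluene (5 mM), 100 °C, Ar sparge
Reagents that add atoms: none
Why: Proposed new method: the benzylidene should exchange first onto the unhindered, electron-rich aryl vinyl ether to give a tethered aryloxycarbene Ru=CH–OAr, which the ortho relationship on ring A holds within reach of the enone methylene; intramolecular [2+2] cycloaddition gives a ruthenacyclobutane, and cycloreversion releases ring C with the C2=C3 bond and Ru=CH2, which carries the chain and is finally lost as ethylene. The closest known reactions are ring-closing metatheses of aryl vinyl ethers bearing ortho alkenyl or allyl groups to benzofurans and chromenes, and of acrylates of 2-vinylphenols to coumarins, with the same catalyst; pairing an enol ether with an α-aryl enone in one closure has not been shown. Ring C closes as a six-membered ring by olefin metathesis between the two terminal methylenes, both of which are expelled, and no stereocentre is formed. The step needs ring closure to outrun both the resting of ruthenium as the aryloxycarbene and intermolecular cross-metathesis: the aryloxycarbene is less stabilised than an alkoxycarbene because the oxygen lone pair is shared with the acyl-substituted ring A, high dilution suppresses dimers, heat with argon sparging removes ethylene, and the 4-pyranone product cannot re-enter the cycle. The silyl and MOM ethers are inert, and no prenyl alkene is yet present to exchange with ethylene.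

Step 11
Reactants: 16 3-[2,5-dimethoxy-4-(triisopropylsilyloxy)phenyl]-5,7-bis(methoxymethoxy)-4H-chromen-4-one
Product: 17 3-(4-hydroxy-2,5-dimethoxyphenyl)-5,7-bis(methoxymethoxy)-4H-chromen-4-one
Conditions: Bu4NF (1.1 equiv), AcOH (1.1 equiv), THF, 0 °C
Reagents that add atoms: none
Why: Fluoride-induced desilylation, driven by the Si–F bond, should free O4' alone, and the acetic acid buffer keeps the base-sensitive pyranone away from free phenoxide.

Step 12
Reactants: 17 3-(4-hydroxy-2,5-dimethoxyphenyl)-5,7-bis(methoxymethoxy)-4H-chromen-4-one; 18 prenyl bromide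
Product: 19 3-{2,5-dimethoxy-4-[(3-methylbut-2-en-1-yl)oxy]phenyl}-5,7-bis(methoxymethoxy)-4H-chromen-4-one
Conditions: K2CO3 (2 equiv), acetone, 50 °C
Reagents that add atoms: none
Why: Williamson etherification of the only free phenol with the allylic bromide should give the O-prenyl ether by SN2 displacement at the primary carbon.

Step 13
Reactants: 19 3-{2,5-dimethoxy-4-[(3-methylbut-2-en-1-yl)oxy]phenyl}-5,7-bis(methoxymethoxy)-4H-chromen-4-one
Product: 20 brandisianin A
Conditions: HCl (aq., ca. 1 M final), MeOH/THF, 40 °C, stopped at full conversion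
Reagents that add atoms: none
Why: Acid-catalysed acetal exchange with methanol should remove both MOM groups (the 5-O acetal is assisted by the peri carbonyl) under dilute, mildly warm conditions chosen to leave the primary aryl prenyl ether intact.

**Compound list**

1 | 2,4,6-trihydroxybenzaldehyde | O=Cc1c(O)cc(O)cc1O | starting material
2 | 2-hydroxy-4,6-bis(methoxymethoxy)benzaldehyde | COCOc1cc(O)c(C=O)c(OCOC)c1 | intermediate
3 | 2,4-bis(methoxymethoxy)-6-(vinyloxy)benzaldehyde | C=COc1cc(OCOC)cc(OCOC)c1C=O | intermediate
4 | 2,5-dimethoxybenzaldehyde | COc1ccc(OC)c(C=O)c1 | starting material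
5 | 2,5-dimethoxyphenyl formate (not isolated) | COc1ccc(OC)c(OC=O)c1 | intermediate
6 | 2,5-dimethoxyphenol | COc1ccc(OC)c(O)c1 | intermediate
7 | 4-bromo-2,5-dimethoxyphenol | COc1cc(Br)c(OC)cc1O | intermediate
8 | (4-bromo-2,5-dimethoxyphenoxy)triisopropylsilane | COc1cc(Br)c(OC)cc1O[Si](C(C)C)(C(C)C)C(C)C | intermediate
9 | [2,5-dimethoxy-4-(triisopropylsilyloxy)phenyl]lithium (not isolated) | [Li]c1cc(OC)c(O[Si](C(C)C)(C(C)C)C(C)C)cc1OC | intermediate
10 | 1-[2,5-dimethoxy-4-(triisopropylsilyloxy)phenyl]ethan-1-one | CC(=O)c1cc(OC)c(O[Si](C(C)C)(C(C)C)C(C)C)cc1OC | intermediate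
11 | (E)-N'-{1-[2,5-dimethoxy-4-(triisopropylsilyloxy)phenyl]ethylidene}-2,4,6-triisopropylbenzenesulfonohydrazide | C/C(=N\NS(=O)(=O)c1c(C(C)C)cc(C(C)C)cc1C(C)C)c1cc(OC)c(O[Si](C(C)C)(C(C)C)C(C)C)cc1OC | intermediate
12 | C,N-dilithiated hydrazone of 11 (not isolated) | [Li]CC(=NN([Li])S(=O)(=O)c1c(C(C)C)cc(C(C)C)cc1C(C)C)c1cc(OC)c(O[Si](C(C)C)(C(C)C)C(C)C)cc1OC | intermediate
13 | 1-[2,5-dimethoxy-4-(triisopropylsilyloxy)phenyl]vinyllithium (not isolated) | [Li]C(=C)c1cc(OC)c(O[Si](C(C)C)(C(C)C)C(C)C)cc1OC | intermediate
14 | 1-[2,4-bis(methoxymethoxy)-6-(vinyloxy)phenyl]-2-[2,5-dimethoxy-4-(triisopropylsilyloxy)phenyl]prop-2-en-1-ol (racemic) | C=COc1cc(OCOC)cc(OCOC)c1C(O)C(=C)c1cc(OC)c(O[Si](C(C)C)(C(C)C)C(C)C)cc1OC | intermediate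
15 | 1-[2,4-bis(methoxymethoxy)-6-(vinyloxy)phenyl]-2-[2,5-dimethoxy-4-(triisopropylsilyloxy)phenyl]prop-2-en-1-one | C=COc1cc(OCOC)cc(OCOC)c1C(=O)C(=C)c1cc(OC)c(O[Si](C(C)C)(C(C)C)C(C)C)cc1OC | intermediate
16 | 3-[2,5-dimethoxy-4-(triisopropylsilyloxy)phenyl]-5,7-bis(methoxymethoxy)-4H-chromen-4-one | COCOc1cc(OCOC)c2c(=O)c(-c3cc(OC)c(O[Si](C(C)C)(C(C)C)C(C)C)cc3OC)coc2c1 | intermediate
17 | 3-(4-hydroxy-2,5-dimethoxyphenyl)-5,7-bis(methoxymethoxy)-4H-chromen-4-one | COCOc1cc(OCOC)c2c(=O)c(-c3cc(OC)c(O)cc3OC)coc2c1 | intermediate
18 | prenyl bromide (1-bromo-3-methylbut-2-ene) | CC(C)=CCBr | starting material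
19 | 3-{2,5-dimethoxy-4-[(3-methylbut-2-en-1-yl)oxy]phenyl}-5,7-bis(methoxymethoxy)-4H-chromen-4-one | COCOc1cc(OCOC)c2c(=O)c(-c3cc(OC)c(OCC=C(C)C)cc3OC)coc2c1 | intermediate
20 | brandisianin A | COc1cc(-c2coc3cc(O)cc(O)c3c2=O)c(OC)cc1OCC=C(C)C | target

**Step count**

Total: 13 steps. Longest linear sequence: 11 steps (steps 3–13, from 2,5-dimethoxybenzaldehyde); steps 1–2 form the ring A branch that joins in step 8.

**Steps most likely to fail**

1. Step 10 (ring-closing metathesis). Ruthenium may come to rest as the aryloxycarbene, possibly chelated by the neighbouring acyl or MOM oxygen, and fail to add to the hindered, electron-poor 1,1-disubstituted alkene; turnover then stops and intermolecular vinyl-ether exchange or thermal catalyst decay takes over. The fallback uses known chemistry, sets out from aldehyde 2 (with hydrazone 11) and returns at compound 16. Aldehyde 2 is deprotonated with NaH in THF and treated with arylvinyllithium 13, generated from 11 as in step 8, to give the phenolic allylic diol F1. MnO2 oxidation should give the 2'-hydroxy enone F2, whose free phenol adds to the enone methylene in a 6-endo oxa-Michael closure on brief treatment with K2CO3 in MeOH, giving the racemic isoflavanone F3. Dehydrogenation of C2–C3 with DDQ in dioxane at 100 °C should then give isoflavone 16.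

2. Step 2 (O-vinylation). The hydrogen-bonded, ortho-disubstituted phenol may be tied up as a copper salicylaldehyde chelate, so C–O coupling is slow and the vinylboroxine is consumed by protodeboronation and homocoupling. The fallback sets out from compound 2 and returns at compound 3. Alkylation with excess 1,2-dibromoethane (K2CO3, DMF, 60 °C) should give the 2-bromoethyl ether F4, and E2 elimination with t-BuOK in THF/DMSO at 0 °C, which the non-enolisable aldehyde tolerates, should give vinyl ether 3.

3. Step 13 (MOM removal). Acid may ionise the aryl prenyl ether (loss of the prenyl group as its allylic cation) or add methanol or HCl across the prenyl alkene in competition with acetal cleavage. The fallback sets out from compound 17 and returns at compound 20, and moves the acid step ahead of prenylation. HCl in MeOH at 50 °C removes both MOM groups from 17 to give the triol F5. Treatment with t-BuOK (2.1 equiv) in DMF at 0 °C forms the 7,4'-dianion, and one equivalent of prenyl bromide 18 should alkylate the less stabilised, more nucleophilic 4'-phenoxide. The 7-phenoxide, delocalised into the pyranone, and the chelated 5-hydroxyl should stay free, so that 20 is obtained directly.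

**Further compounds**

F1 | step 10 | 1-[2-hydroxy-4,6-bis(methoxymethoxy)phenyl]-2-[2,5-dimethoxy-4-(triisopropylsilyloxy)phenyl]prop-2-en-1-ol (racemic) | COCOc1cc(O)c(C(O)C(=C)c2cc(OC)c(O[Si](C(C)C)(C(C)C)C(C)C)cc2OC)c(OCOC)c1
F2 | step 10 | 1-[2-hydroxy-4,6-bis(methoxymethoxy)phenyl]-2-[2,5-dimethoxy-4-(triisopropylsilyloxy)phenyl]prop-2-en-1-one | COCOc1cc(O)c(C(=O)C(=C)c2cc(OC)c(O[Si](C(C)C)(C(C)C)C(C)C)cc2OC)c(OCOC)c1
F3 | step 10 | 3-[2,5-dimethoxy-4-(triisopropylsilyloxy)phenyl]-5,7-bis(methoxymethoxy)chroman-4-one (racemic) | COCOc1cc(OCOC)c2c(c1)OCC(c1cc(OC)c(O[Si](C(C)C)(C(C)C)C(C)C)cc1OC)C2=O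
F4 | step 2 | 2-(2-bromoethoxy)-4,6-bis(methoxymethoxy)benzaldehyde | COCOc1cc(OCCBr)c(C=O)c(OCOC)c1
F5 | step 13 | 5,7-dihydroxy-3-(4-hydroxy-2,5-dimethoxyphenyl)-4H-chromen-4-one | COc1cc(-c2coc3cc(O)cc(O)c3c2=O)c(OC)cc1O
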